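**Plan**

- Retrosynthetic cuts: (a) the ring A C–C bond to the 1,1-dimethylallyl group, back to an aryl prenyl ether; (b) the propane chain next to ring B, back to a 2'-hydroxychalcone made from a ring B aldehyde and a ring A methyl ketone; (c) in ring B both O1–C7a and C3–C3a in one operation, back to an ortho-iodoaryl ether and a terminal epoxide; (d) the C4–prenyl bond.
- Forward order: the ring B benzaldehyde is prenylated, iodinated ortho to its hydroxyl and protected; a palladium/norbornene annulation with an (R)-epoxide then builds the dihydrofuran ring; aldol union with the ring A ketone, alkene hydrogenation and deoxygenation give the 1,3-diarylpropane; a Claisen rearrangement and MOM removal finish.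
- Enabling feature (benzofuran numbering O1, C2, C3, C3a, C4–C7, C7a): O1 sits on C7a, which is flanked by the oxygen-bearing C7 and by C3a carrying the ring CH2 (C3). This is an ipso C–O bond beside an ortho C–C bond and an ortho substituent. C2 is a carbinol carbon bearing CMe2OH, the opened form of a terminal epoxide.
- Stereochemistry: the only stereocentre (C2, R) comes from methyl (R)-glycidate; no bond to it is broken afterwards.

Key step: step 5

Remark: the stereocentre of the target is read as R; the three starting materials and the reagents named are taken as purchasable. In step names, "DBF" stands for the (2R)-2-(2-hydroxypropan-2-yl)-7-(methoxymethoxy)-4-(3-methylbut-2-en-1-yl)-2,3-dihydro-1-benzofuran-5-yl group.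

**Step 1**
Reactants: 1 2-bromo-5-hydroxybenzaldehyde
Product: 2 5-hydroxy-2-(3-methylbut-2-en-1-yl)benzaldehyde
Conditions: tributyl(3-methylbut-2-en-1-yl)stannane, Pd(PPh3)4 (5 mol %), DMF, 95 °C
Reagents that add atoms: tributyl(3-methylbut-2-en-1-yl)stannane, CCCC[Sn](CCCC)(CCCC)CC=C(C)C
Why: Stille coupling at the C–Br bond activated by the ortho formyl group should transfer the prenyl group through its CH2 end (linear product), and the free phenol is tolerated.

**Step 2**
Reactants: 2 5-hydroxy-2-(3-methylbut-2-en-1-yl)benzaldehyde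
Product: 3 5-hydroxy-4-iodo-2-(3-methylbut-2-en-1-yl)benzaldehyde
Conditions: I2, NaHCO3, THF/H2O, 0 °C to rt
Reagents that add atoms: iodine, II
Why: Electrophilic iodination of the phenoxide should go to C4, because the para position is blocked by the prenyl group and the other ortho position lies between OH and CHO; the phenoxide should react far faster with iodine than the trisubstituted alkene does.

**Step 3**
Reactants: 3 5-hydroxy-4-iodo-2-(3-methylbut-2-en-1-yl)benzaldehyde
Product: 4 4-iodo-5-(methoxymethoxy)-2-(3-methylbut-2-en-1-yl)benzaldehyde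
Conditions: MOMCl, i-Pr2NEt, CH2Cl2, 0 °C to rt
Reagents that add atoms: chloromethyl methyl ether, COCCl
Why: O-alkylation of the phenol gives a base-stable MOM ether, which also serves as the ortho substituent that the annulation in step 5 requires.

**Step 4**
Reactants: 5 methyl (2R)-oxirane-2-carboxylate
Product: 7 triethyl({2-[(2R)-oxiran-2-yl]propan-2-yl}oxy)silane, via epoxy alcohol 6 (not isolated)
Conditions: MeMgCl (2.2 equiv), THF, −78 °C; aq. NH4Cl, extraction, drying; then Et3SiOTf, 2,6-lutidine, CH2Cl2, −78 to 0 °C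
Reagents that add atoms: methylmagnesium chloride, C[Mg]Cl; triethylsilyl trifluoromethanesulfonate, CC[Si](CC)(CC)OS(=O)(=O)C(F)(F)F
Why: Double Grignard addition to the ester, which is far more electrophilic than the epoxide at low temperature, leaves the stereocentre untouched, and silylation of the volatile tertiary alcohol masks a hydroxyl that could otherwise trigger Payne-type epoxide migration or bind palladium in step 5.

**Step 5**
Reactants: 4 4-iodo-5-(methoxymethoxy)-2-(3-methylbut-2-en-1-yl)benzaldehyde; 7 triethyl({2-[(2R)-oxiran-2-yl]propan-2-yl}oxy)silane (3 equiv)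
Product: 9 (2R)-2-(2-hydroxypropan-2-yl)-7-(methoxymethoxy)-4-(3-methylbut-2-en-1-yl)-2,3-dihydro-1-benzofuran-5-carbaldehyde, via silyl ether 8 (not isolated)
Conditions: Pd(OAc)2 (10 mol %), RuPhos (20 mol %), isopropyl bicyclo[2.2.1]hept-5-ene-2-carboxylate (0.5 equiv), Cs2CO3 (2 equiv), DMF, 110 °C; then Bu4NF, THF, rt
Reagents that add atoms: none
Why: Zerovalent palladium inserts into the C–I bond of 4, norbornene carbopalladation and carbonate-assisted palladation of the only free ortho C–H (C3 of 4) give an aryl–norbornyl palladacycle, which opens epoxide 7 at its unhindered CH2 end (oxidative addition to tetravalent palladium) and forms the C3a–C3 bond by C(sp2)–C(sp3) reductive elimination. With both ortho positions now substituted, norbornene is expelled by β-carbon elimination and the resulting arylpalladium alkoxide undergoes C–O reductive elimination at the ipso carbon. The closest known reaction type is the palladium/norbornene (Catellani-type) annulation of ortho-substituted aryl iodides with epoxides to 2,3-dihydrobenzofurans. The one ring closed, the five-membered dihydrofuran, closes by C(aryl)–O reductive elimination from a six-membered oxapalladacycle, forming O1–C7a. The C2 stereocentre is the carbinol carbon of 7, whose C–O bond is never broken, so the R configuration is carried over unchanged. The step needs ortho-alkylation before ipso termination, attack at the epoxide CH2 and C–O reductive elimination in preference to β-hydride loss; these should be secured by the OMOM group on the other ortho carbon, by the quaternary silyloxy carbon next to the epoxide CH, and by the bulky RuPhos ligand together with the para formyl group.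

**Step 6**
Reactants: 10 1-(2,4-dihydroxyphenyl)ethan-1-one
Product: 11 1-{2-hydroxy-4-[(3-methylbut-2-en-1-yl)oxy]phenyl}ethan-1-one
Conditions: 1-bromo-3-methylbut-2-ene, K2CO3, acetone, reflux
Reagents that add atoms: 1-bromo-3-methylbut-2-ene, CC(C)=CCBr
Why: Williamson etherification should occur only at the 4-hydroxyl, because the 2-hydroxyl is held in a hydrogen bond to the acetyl group.

**Step 7**
Reactants: 9 DBF-carbaldehyde; 11 1-{2-hydroxy-4-[(3-methylbut-2-en-1-yl)oxy]phenyl}ethan-1-one
Product: 12 (2E)-3-DBF-1-{2-hydroxy-4-[(3-methylbut-2-en-1-yl)oxy]phenyl}prop-2-en-1-one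
Conditions: KOH (50 % aq.), EtOH, rt
Reagents that add atoms: none
Why: Claisen–Schmidt condensation (aldol addition, then E1cB dehydration) should give the E-chalcone, and the MOM ether, both prenyl groups and the tertiary alcohol are stable to hydroxide.

**Step 8**
Reactants: 12 (2E)-3-DBF-1-{2-hydroxy-4-[(3-methylbut-2-en-1-yl)oxy]phenyl}prop-2-en-1-one
Product: 13 3-DBF-1-{2-hydroxy-4-[(3-methylbut-2-en-1-yl)oxy]phenyl}propan-1-one
Conditions: H2 (1 atm), RhCl(PPh3)3 (10 mol %), benzene/EtOH 1:1, rt
Reagents that add atoms: none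
Why: Homogeneous hydrogenation with RhCl(PPh3)3 selects by alkene substitution, so the disubstituted enone C=C should be reduced while the trisubstituted alkenes of the O-prenyl and C-prenyl groups and the aryl ethers remain.

**Step 9**
Reactants: 13 3-DBF-1-{2-hydroxy-4-[(3-methylbut-2-en-1-yl)oxy]phenyl}propan-1-one
Product: 15 2-(3-DBF-propyl)-5-[(3-methylbut-2-en-1-yl)oxy]phenol, via aryl ethyl carbonate 14 (not isolated)
Conditions: ClCO2Et, Et3N, THF, 0 °C; then NaBH4, H2O, 0 °C to rt
Reagents that add atoms: none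
Why: Reduction of the ketone in the O-ethoxycarbonyl derivative gives a benzylic alkoxide that expels the carbonate to form an ortho-quinone methide, and hydride 1,4-addition to it gives the ortho-alkylphenol, a known deoxygenation of 2-hydroxyaryl ketones that needs no acid or hydrogenolysis.

**Step 10**
Reactants: 15 2-(3-DBF-propyl)-5-[(3-methylbut-2-en-1-yl)oxy]phenol
Product: 16 4-(3-DBF-propyl)-6-(2-methylbut-3-en-2-yl)benzene-1,3-diol
Conditions: N,N-diethylaniline, 170 °C, degassed, sealed tube
Reagents that add atoms: none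
Why: Aromatic Claisen ([3,3]-sigmatropic) rearrangement of the aryl prenyl ether delivers the 1,1-dimethylallyl group with allylic inversion to an ortho carbon; the position para to the free hydroxyl should be preferred, since the other ortho carbon lies between two oxygen substituents.

**Step 11**
Reactants: 16 4-(3-DBF-propyl)-6-(2-methylbut-3-en-2-yl)benzene-1,3-diol
Product: 17 4-{3-[(2R)-7-hydroxy-2-(2-hydroxypropan-2-yl)-4-(3-methylbut-2-en-1-yl)-2,3-dihydro-1-benzofuran-5-yl]propyl}-6-(2-methylbut-3-en-2-yl)benzene-1,3-diol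
Conditions: HCl (3 M aq.), MeOH, 40 °C
Reagents that add atoms: none
Why: Acid-catalysed methanolysis of the aryl MOM acetal should free the last phenol under conditions mild enough for the prenyl group, the ortho-(1,1-dimethylallyl)phenol and the tertiary alcohol.

**Compound list**

1 | 2-bromo-5-hydroxybenzaldehyde | O=Cc1cc(O)ccc1Br | starting material
2 | 5-hydroxy-2-(3-methylbut-2-en-1-yl)benzaldehyde | O=Cc1cc(O)ccc1CC=C(C)C | intermediate
3 | 5-hydroxy-4-iodo-2-(3-methylbut-2-en-1-yl)benzaldehyde | O=Cc1cc(O)c(I)cc1CC=C(C)C | intermediate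
4 | 4-iodo-5-(methoxymethoxy)-2-(3-methylbut-2-en-1-yl)benzaldehyde | O=Cc1cc(OCOC)c(I)cc1CC=C(C)C | intermediate
5 | methyl (2R)-oxirane-2-carboxylate | COC(=O)[C@H]1CO1 | starting material
6 | 2-[(2R)-oxiran-2-yl]propan-2-ol | CC(C)(O)[C@H]1CO1 | intermediate
7 | triethyl({2-[(2R)-oxiran-2-yl]propan-2-yl}oxy)silane | CC[Si](CC)(CC)OC(C)(C)[C@H]1CO1 | intermediate
8 | (2R)-7-(methoxymethoxy)-4-(3-methylbut-2-en-1-yl)-2-{2-[(triethylsilyl)oxy]propan-2-yl}-2,3-dihydro-1-benzofuran-5-carbaldehyde | O=Cc1cc(OCOC)c2c(c1CC=C(C)C)C[C@H](C(C)(C)O[Si](CC)(CC)CC)O2 | intermediate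
9 | (2R)-2-(2-hydroxypropan-2-yl)-7-(methoxymethoxy)-4-(3-methylbut-2-en-1-yl)-2,3-dihydro-1-benzofuran-5-carbaldehyde | O=Cc1cc(OCOC)c2c(c1CC=C(C)C)C[C@H](C(C)(C)O)O2 | intermediate
10 | 1-(2,4-dihydroxyphenyl)ethan-1-one | CC(=O)c1ccc(O)cc1O | starting material
11 | 1-{2-hydroxy-4-[(3-methylbut-2-en-1-yl)oxy]phenyl}ethan-1-one | CC(=O)c1ccc(OCC=C(C)C)cc1O | intermediate
12 | (2E)-1-{2-hydroxy-4-[(3-methylbut-2-en-1-yl)oxy]phenyl}-3-[(2R)-2-(2-hydroxypropan-2-yl)-7-(methoxymethoxy)-4-(3-methylbut-2-en-1-yl)-2,3-dihydro-1-benzofuran-5-yl]prop-2-en-1-one | CC(C)=CCOc1ccc(C(=O)/C=C/c2cc(OCOC)c3c(c2CC=C(C)C)C[C@H](C(C)(C)O)O3)c(O)c1 | intermediate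
13 | 1-{2-hydroxy-4-[(3-methylbut-2-en-1-yl)oxy]phenyl}-3-[(2R)-2-(2-hydroxypropan-2-yl)-7-(methoxymethoxy)-4-(3-methylbut-2-en-1-yl)-2,3-dihydro-1-benzofuran-5-yl]propan-1-one | CC(C)=CCOc1ccc(C(=O)CCc2cc(OCOC)c3c(c2CC=C(C)C)C[C@H](C(C)(C)O)O3)c(O)c1 | intermediate
14 | ethyl 2-{3-[(2R)-2-(2-hydroxypropan-2-yl)-7-(methoxymethoxy)-4-(3-methylbut-2-en-1-yl)-2,3-dihydro-1-benzofuran-5-yl]propanoyl}-5-[(3-methylbut-2-en-1-yl)oxy]phenyl carbonate | CCOC(=O)Oc1cc(OCC=C(C)C)ccc1C(=O)CCc1cc(OCOC)c2c(c1CC=C(C)C)C[C@H](C(C)(C)O)O2 | intermediate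
15 | 2-{3-[(2R)-2-(2-hydroxypropan-2-yl)-7-(methoxymethoxy)-4-(3-methylbut-2-en-1-yl)-2,3-dihydro-1-benzofuran-5-yl]propyl}-5-[(3-methylbut-2-en-1-yl)oxy]phenol | CC(C)=CCOc1ccc(CCCc2cc(OCOC)c3c(c2CC=C(C)C)C[C@H](C(C)(C)O)O3)c(O)c1 | intermediate
16 | 4-{3-[(2R)-2-(2-hydroxypropan-2-yl)-7-(methoxymethoxy)-4-(3-methylbut-2-en-1-yl)-2,3-dihydro-1-benzofuran-5-yl]propyl}-6-(2-methylbut-3-en-2-yl)benzene-1,3-diol | C=CC(C)(C)c1cc(CCCc2cc(OCOC)c3c(c2CC=C(C)C)C[C@H](C(C)(C)O)O3)c(O)cc1O | intermediate
17 | 4-{3-[(2R)-7-hydroxy-2-(2-hydroxypropan-2-yl)-4-(3-methylbut-2-en-1-yl)-2,3-dihydro-1-benzofuran-5-yl]propyl}-6-(2-methylbut-3-en-2-yl)benzene-1,3-diol | C=CC(C)(C)c1cc(CCCc2cc(O)c3c(c2CC=C(C)C)C[C@H](C(C)(C)O)O3)c(O)cc1O | target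

**Step count**

Total step count: 11. Longest linear sequence: 9 steps (steps 1, 2, 3, 5, 7, 8, 9, 10, 11).

**Steps most likely to fail**

Step 5. The C–H bond to be palladated is flanked by the prenyl-bearing carbon, so palladacycle formation may be slow. The arylpalladium alkoxide may also lose a β-hydride or be protonated instead of undergoing C–O reductive elimination. The fallback makes the same two ring bonds one at a time by polar and copper chemistry, with bromine as a place-holder for the prenyl group. It sets out from 1 and 7 and comes back at 8.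
- Iodination of 1 (I2, NaHCO3) should give 2-bromo-5-hydroxy-4-iodobenzaldehyde F1.
- Acetalisation (ethylene glycol, TsOH, toluene, water removal) gives 4-bromo-5-(1,3-dioxolan-2-yl)-2-iodophenol F2.
- MOMCl with i-Pr2NEt gives 2-[2-bromo-4-iodo-5-(methoxymethoxy)phenyl]-1,3-dioxolane F3.
- LiN(i-Pr)2 in THF at −78 °C should remove the acidic proton between bromine and iodine; the aryllithium opens 7 at its CH2 end with BF3·OEt2 to give (2R)-1-[2-bromo-3-(1,3-dioxolan-2-yl)-6-iodo-5-(methoxymethoxy)phenyl]-3-methyl-3-[(triethylsilyl)oxy]butan-2-ol F4.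
- Intramolecular Ullmann-type O-arylation (CuI, 1,10-phenanthroline, Cs2CO3, toluene, 110 °C) should close the ring at the C–I bond in preference to the C–Br bond, giving 2-[(2R)-4-bromo-7-(methoxymethoxy)-2-{2-[(triethylsilyl)oxy]propan-2-yl}-2,3-dihydro-1-benzofuran-5-yl]-1,3-dioxolane F5.
- Pyridinium tosylate in acetone/water frees the aldehyde, giving (2R)-4-bromo-7-(methoxymethoxy)-2-{2-[(triethylsilyl)oxy]propan-2-yl}-2,3-dihydro-1-benzofuran-5-carbaldehyde F6.
- Stille coupling of F6 with tributyl(3-methylbut-2-en-1-yl)stannane and Pd(PPh3)4 gives 8, which is desilylated to 9 as in step 5.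

Step 10. The prenyl group may migrate to the carbon between the two oxygens instead of the one para to the hydroxyl. The first-formed ortho-(1,1-dimethylallyl)phenol may also react further at this temperature (abnormal Claisen isomerisation, or addition of the phenol to the vinyl group). The fallback moves the rearrangement to the ketone stage, where the ether is para to a carbonyl and the 2-oxygen is acylated and not chelated, the pattern for which migration to the required carbon has close precedent. It sets out from 14 and comes back at 16.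
- Carbonate 14 is isolated after the first half of step 9 and heated in N,N-diethylaniline to give ethyl 5-hydroxy-4-(2-methylbut-3-en-2-yl)-2-{3-[(2R)-2-(2-hydroxypropan-2-yl)-7-(methoxymethoxy)-4-(3-methylbut-2-en-1-yl)-2,3-dihydro-1-benzofuran-5-yl]propanoyl}phenyl carbonate F7.
- NaBH4 in aqueous THF then carries out the ortho-quinone methide deoxygenation and gives 16 directly.

Step 8. Hydrogenation of the chelated, conjugated enone may stall, or rhodium hydride may isomerise the allyl-type aryl ether. The fallback removes the carbonyl first and reduces an unpolarised alkene afterwards. It sets out from 12 and comes back at 15.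
- ClCO2Et with Et3N gives ethyl 2-{(2E)-3-[(2R)-2-(2-hydroxypropan-2-yl)-7-(methoxymethoxy)-4-(3-methylbut-2-en-1-yl)-2,3-dihydro-1-benzofuran-5-yl]prop-2-enoyl}-5-[(3-methylbut-2-en-1-yl)oxy]phenyl carbonate F8.
- NaBH4 reduces F8 through the vinylogous ortho-quinone methide to 2-{(2E)-3-[(2R)-2-(2-hydroxypropan-2-yl)-7-(methoxymethoxy)-4-(3-methylbut-2-en-1-yl)-2,3-dihydro-1-benzofuran-5-yl]prop-2-en-1-yl}-5-[(3-methylbut-2-en-1-yl)oxy]phenol F9; a double-bond isomer would converge in the next operation.
- Diimide (TsNHNH2, NaOAc, THF/H2O, reflux) should reduce the disubstituted alkene of F9 faster than the trisubstituted prenyl alkenes, giving 15.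

**Further compounds**

F1 | step 5 | 2-bromo-5-hydroxy-4-iodobenzaldehyde | O=Cc1cc(O)c(I)cc1Br
F2 | step 5 | 4-bromo-5-(1,3-dioxolan-2-yl)-2-iodophenol | Oc1cc(C2OCCO2)c(Br)cc1I
F3 | step 5 | 2-[2-bromo-4-iodo-5-(methoxymethoxy)phenyl]-1,3-dioxolane | COCOc1cc(C2OCCO2)c(Br)cc1I
F4 | step 5 | (2R)-1-[2-bromo-3-(1,3-dioxolan-2-yl)-6-iodo-5-(methoxymethoxy)phenyl]-3-methyl-3-[(triethylsilyl)oxy]butan-2-ol | COCOc1cc(C2OCCO2)c(Br)c(C[C@@H](O)C(C)(C)O[Si](CC)(CC)CC)c1I
F5 | step 5 | 2-[(2R)-4-bromo-7-(methoxymethoxy)-2-{2-[(triethylsilyl)oxy]propan-2-yl}-2,3-dihydro-1-benzofuran-5-yl]-1,3-dioxolane | COCOc1cc(C2OCCO2)c(Br)c2C[C@H](C(C)(C)O[Si](CC)(CC)CC)Oc12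
F6 | step 5 | (2R)-4-bromo-7-(methoxymethoxy)-2-{2-[(triethylsilyl)oxy]propan-2-yl}-2,3-dihydro-1-benzofuran-5-carbaldehyde | O=Cc1cc(OCOC)c2c(c1Br)C[C@H](C(C)(C)O[Si](CC)(CC)CC)O2
F7 | step 10 | ethyl 5-hydroxy-4-(2-methylbut-3-en-2-yl)-2-{3-[(2R)-2-(2-hydroxypropan-2-yl)-7-(methoxymethoxy)-4-(3-methylbut-2-en-1-yl)-2,3-dihydro-1-benzofuran-5-yl]propanoyl}phenyl carbonate | CCOC(=O)Oc1cc(O)c(C(C)(C)C=C)cc1C(=O)CCc1cc(OCOC)c2c(c1CC=C(C)C)C[C@H](C(C)(C)O)O2
F8 | step 8 | ethyl 2-{(2E)-3-[(2R)-2-(2-hydroxypropan-2-yl)-7-(methoxymethoxy)-4-(3-methylbut-2-en-1-yl)-2,3-dihydro-1-benzofuran-5-yl]prop-2-enoyl}-5-[(3-methylbut-2-en-1-yl)oxy]phenyl carbonate | CCOC(=O)Oc1cc(OCC=C(C)C)ccc1C(=O)/C=C/c1cc(OCOC)c2c(c1CC=C(C)C)C[C@H](C(C)(C)O)O2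
F9 | step 8 | 2-{(2E)-3-[(2R)-2-(2-hydroxypropan-2-yl)-7-(methoxymethoxy)-4-(3-methylbut-2-en-1-yl)-2,3-dihydro-1-benzofuran-5-yl]prop-2-en-1-yl}-5-[(3-methylbut-2-en-1-yl)oxy]phenol | CC(C)=CCOc1ccc(C/C=C/c2cc(OCOC)c3c(c2CC=C(C)C)C[C@H](C(C)(C)O)O3)c(O)c1
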